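**Retrosynthetic overview**
- The target (7S,8R, anti/erythro) comes from its C7 epimer, the (7R,8R) syn alcohol, by Mitsunobu inversion at the benzylic carbinol.
- The C9 methyl comes from CH2OTs, which comes from CH2OH, which comes from an N-acyl oxazolidinone (reductive auxiliary removal, then hydride deoxygenation).
- Key C7–C8 bond: Evans boron syn-aldol of an N-(aryloxyacetyl)-(S)-4-benzyloxazolidinone with 3,4,5-trimethoxybenzaldehyde; this sets C8 for good and C7 provisionally.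
- The aryloxyacetyl imide comes from 4-allyl-2,6-dimethoxyphenol, ethyl bromoacetate and (S)-4-benzyl-2-oxazolidinone.
- No ring is formed: both benzene rings are bought, and the oxazolidinone ring is a recovered auxiliary.

Assumption: neolignan numbering is used (C7 = carbinol carbon, C8 = aryloxy-bearing carbon, C9 = methyl); the given SMILES is read as (7S,8R).

**Route**

Step 1
Reactants: 1 4-allyl-2,6-dimethoxyphenol (methoxyeugenol); 2 ethyl bromoacetate
Product: 3 ethyl 2-(4-allyl-2,6-dimethoxyphenoxy)acetate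
Conditions: K2CO3 (2 equiv), acetone, reflux
Reagents that add atoms: none
Why: Williamson ether synthesis; the phenoxide displaces bromide from the activated α-bromo ester by SN2, and no stereocentre is involved.

Step 2
Reactants: 3 ethyl 2-(4-allyl-2,6-dimethoxyphenoxy)acetate
Product: 4 2-(4-allyl-2,6-dimethoxyphenoxy)acetic acid
Conditions: LiOH·H2O (2 equiv), THF/H2O 3:1, rt; then 1 M HCl to pH 2
Reagents that add atoms: lithium hydroxide, [Li+].[OH-]
Why: Ester saponification; aryl ethers and the allyl group are inert to aqueous hydroxide at room temperature.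

Step 3
Reactants: 4 2-(4-allyl-2,6-dimethoxyphenoxy)acetic acid; 5 (S)-4-benzyl-2-oxazolidinone
Product: 7 (S)-3-[2-(4-allyl-2,6-dimethoxyphenoxy)acetyl]-4-benzyloxazolidin-2-one, via mixed pivalic anhydride 6 (not isolated)
Conditions: PivCl (1.05 equiv), Et3N (2.5 equiv), THF, −20 °C; then LiCl (1.1 equiv), 5, −20 °C → rt
Reagents that add atoms: pivaloyl chloride, CC(C)(C)C(=O)Cl (its acyl group is present only in 6)
Why: N-acylation through a mixed anhydride; the hindered pivaloyl carbonyl steers the oxazolidinone to the aryloxyacetyl carbonyl, and the auxiliary stereocentre is untouched.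

Step 4
Reactants: 7 (S)-3-[2-(4-allyl-2,6-dimethoxyphenoxy)acetyl]-4-benzyloxazolidin-2-one; 8 3,4,5-trimethoxybenzaldehyde
Product: 11 (S)-3-[(2S,3R)-2-(4-allyl-2,6-dimethoxyphenoxy)-3-hydroxy-3-(3,4,5-trimethoxyphenyl)propanoyl]-4-benzyloxazolidin-2-one, via Z-dibutylboron enolate 9 (not isolated), via dibutylboron aldolate 10 (not isolated)
Conditions: Bu2BOTf (1.2 equiv), i-Pr2NEt (1.4 equiv), CH2Cl2, −78 → 0 °C; 8 (1.3 equiv), −78 → 0 °C; then pH 7 buffer, MeOH, 30% H2O2, 0 °C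
Reagents that add atoms: dibutylboron triflate, CCCCB(CCCC)OS(=O)(=O)C(F)(F)F (boron and butyl groups are present only in 9 and 10)
Why: Evans syn-aldol; the Z(O)-boron enolate reacts through a Zimmerman–Traxler chair on the face opposite the benzyl group, which sets C8 (final R) and C7 (R, syn to C8) together.

Step 5
Reactants: 11 the syn-aldol adduct
Product: 12 (S)-3-[(2S,3R)-2-(4-allyl-2,6-dimethoxyphenoxy)-3-[(tert-butyldimethylsilyl)oxy]-3-(3,4,5-trimethoxyphenyl)propanoyl]-4-benzyloxazolidin-2-one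
Conditions: TBSOTf (1.5 equiv), 2,6-lutidine (2.5 equiv), CH2Cl2, 0 °C
Reagents that add atoms: tert-butyldimethylsilyl triflate, CC(C)(C)[Si](C)(C)OS(=O)(=O)C(F)(F)F
Why: O-silylation with a silyl triflate and a hindered base protects the benzylic hydroxyl, blocks retro-aldol cleavage and keeps the two oxygens distinct in later steps.

Step 6
Reactants: 12 the TBS-protected imide
Product: 13 (2R,3R)-2-(4-allyl-2,6-dimethoxyphenoxy)-3-[(tert-butyldimethylsilyl)oxy]-3-(3,4,5-trimethoxyphenyl)propan-1-ol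
Conditions: LiBH4 (2 equiv), H2O (2 equiv), Et2O/THF, 0 °C; then aq. NH4Cl
Reagents that add atoms: none
Why: Reductive cleavage of the N-acyl oxazolidinone by hydride attack at the exocyclic carbonyl; no stereocentre is touched (the C2 descriptor changes from S to R only because the CIP priorities change).

Step 7
Reactants: 13 the primary alcohol
Product: 14 (2R,3R)-2-(4-allyl-2,6-dimethoxyphenoxy)-3-[(tert-butyldimethylsilyl)oxy]-3-(3,4,5-trimethoxyphenyl)propyl 4-methylbenzenesulfonate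
Conditions: TsCl (1.5 equiv), Et3N (3 equiv), DMAP (0.1 equiv), CH2Cl2, 0 °C → rt
Reagents that add atoms: p-toluenesulfonyl chloride, Cc1ccc(cc1)S(=O)(=O)Cl
Why: Sulfonylation of the only free (primary) hydroxyl turns C9–O into a leaving group.

Step 8
Reactants: 14 the primary tosylate
Product: 15 tert-butyl{[(1R,2R)-2-(4-allyl-2,6-dimethoxyphenoxy)-1-(3,4,5-trimethoxyphenyl)propyl]oxy}dimethylsilane
Conditions: LiEt3BH (3 equiv), THF, 0 °C → rt; then H2O
Reagents that add atoms: none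
Why: SN2 hydride displacement of a primary tosylate (Super-Hydride deoxygenation) turns CH2OTs into the C9 methyl; the silyl ether, aryl ethers and alkene are inert.

Step 9
Reactants: 15 the TBS ether
Product: 16 (1R,2R)-2-(4-allyl-2,6-dimethoxyphenoxy)-1-(3,4,5-trimethoxyphenyl)propan-1-ol (the 7R,8R syn/threo alcohol)
Conditions: TBAF (1.5 equiv), THF, 0 °C → rt; then H2O
Reagents that add atoms: none
Why: Fluoride-mediated desilylation, driven by Si–F bond formation; the C–O bond at C7 is not broken, so the configuration is kept.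

Step 10
Reactants: 16 the (1R,2R) alcohol
Product: 17 (1S,2R)-2-(4-allyl-2,6-dimethoxyphenoxy)-1-(3,4,5-trimethoxyphenyl)propyl 4-nitrobenzoate
Conditions: 4-nitrobenzoic acid (3 equiv), PPh3 (3 equiv), DIAD (3 equiv), THF, 0 °C → rt
Reagents that add atoms: 4-nitrobenzoic acid, O=C(O)c1ccc(cc1)[N+](=O)[O-]
Why: Mitsunobu reaction; the carboxylate displaces the alkoxyphosphonium group by SN2, which inverts C7 from R to S and gives the anti (erythro) relationship to the unchanged C8.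

Step 11
Reactants: 17 the inverted 4-nitrobenzoate
Product: 18 (1S,2R)-2-(4-allyl-2,6-dimethoxyphenoxy)-1-(3,4,5-trimethoxyphenyl)propan-1-ol
Conditions: K2CO3 (0.5 equiv), MeOH, rt
Reagents that add atoms: none
Why: Base-catalysed transesterification (methanolysis) cleaves the acyl–oxygen bond of the activated ester, so the C7–O bond and both stereocentres are untouched.

**Compound list**
1 | 4-allyl-2,6-dimethoxyphenol | C=CCc1cc(OC)c(O)c(OC)c1 | starting material
2 | ethyl bromoacetate | CCOC(=O)CBr | starting material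
3 | ethyl 2-(4-allyl-2,6-dimethoxyphenoxy)acetate | C=CCc1cc(OC)c(OCC(=O)OCC)c(OC)c1 | intermediate
4 | 2-(4-allyl-2,6-dimethoxyphenoxy)acetic acid | C=CCc1cc(OC)c(OCC(=O)O)c(OC)c1 | intermediate
5 | (S)-4-benzyl-2-oxazolidinone | O=C1N[C@@H](Cc2ccccc2)CO1 | starting material
6 | 2-(4-allyl-2,6-dimethoxyphenoxy)acetic pivalic anhydride | C=CCc1cc(OC)c(OCC(=O)OC(=O)C(C)(C)C)c(OC)c1 | intermediate
7 | (S)-3-[2-(4-allyl-2,6-dimethoxyphenoxy)acetyl]-4-benzyloxazolidin-2-one | C=CCc1cc(OC)c(OCC(=O)N2[C@@H](Cc3ccccc3)COC2=O)c(OC)c1 | intermediate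
8 | 3,4,5-trimethoxybenzaldehyde | COc1cc(C=O)cc(OC)c1OC | starting material
9 | Z-dibutylboron enolate of 7 | CCCCB(CCCC)O/C(=C\Oc1c(OC)cc(CC=C)cc1OC)N1[C@@H](Cc2ccccc2)COC1=O | intermediate
10 | dibutylboron aldolate (O-dibutylboryl derivative of 11) | C=CCc1cc(OC)c(O[C@@H]([C@H](OB(CCCC)CCCC)c2cc(OC)c(OC)c(OC)c2)C(=O)N2[C@@H](Cc3ccccc3)COC2=O)c(OC)c1 | intermediate
11 | (S)-3-[(2S,3R)-2-(4-allyl-2,6-dimethoxyphenoxy)-3-hydroxy-3-(3,4,5-trimethoxyphenyl)propanoyl]-4-benzyloxazolidin-2-one | C=CCc1cc(OC)c(O[C@@H]([C@H](O)c2cc(OC)c(OC)c(OC)c2)C(=O)N2[C@@H](Cc3ccccc3)COC2=O)c(OC)c1 | intermediate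
12 | (S)-3-[(2S,3R)-2-(4-allyl-2,6-dimethoxyphenoxy)-3-[(tert-butyldimethylsilyl)oxy]-3-(3,4,5-trimethoxyphenyl)propanoyl]-4-benzyloxazolidin-2-one | C=CCc1cc(OC)c(O[C@@H]([C@H](O[Si](C)(C)C(C)(C)C)c2cc(OC)c(OC)c(OC)c2)C(=O)N2[C@@H](Cc3ccccc3)COC2=O)c(OC)c1 | intermediate
13 | (2R,3R)-2-(4-allyl-2,6-dimethoxyphenoxy)-3-[(tert-butyldimethylsilyl)oxy]-3-(3,4,5-trimethoxyphenyl)propan-1-ol | C=CCc1cc(OC)c(O[C@@H]([C@H](O[Si](C)(C)C(C)(C)C)c2cc(OC)c(OC)c(OC)c2)CO)c(OC)c1 | intermediate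
14 | (2R,3R)-2-(4-allyl-2,6-dimethoxyphenoxy)-3-[(tert-butyldimethylsilyl)oxy]-3-(3,4,5-trimethoxyphenyl)propyl 4-methylbenzenesulfonate | C=CCc1cc(OC)c(O[C@@H]([C@H](O[Si](C)(C)C(C)(C)C)c2cc(OC)c(OC)c(OC)c2)COS(=O)(=O)c2ccc(C)cc2)c(OC)c1 | intermediate
15 | tert-butyl{[(1R,2R)-2-(4-allyl-2,6-dimethoxyphenoxy)-1-(3,4,5-trimethoxyphenyl)propyl]oxy}dimethylsilane | C=CCc1cc(OC)c(O[C@H](C)[C@H](O[Si](C)(C)C(C)(C)C)c2cc(OC)c(OC)c(OC)c2)c(OC)c1 | intermediate
16 | (1R,2R)-2-(4-allyl-2,6-dimethoxyphenoxy)-1-(3,4,5-trimethoxyphenyl)propan-1-ol | C=CCc1cc(OC)c(O[C@H](C)[C@H](O)c2cc(OC)c(OC)c(OC)c2)c(OC)c1 | intermediate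
17 | (1S,2R)-2-(4-allyl-2,6-dimethoxyphenoxy)-1-(3,4,5-trimethoxyphenyl)propyl 4-nitrobenzoate | C=CCc1cc(OC)c(O[C@H](C)[C@@H](OC(=O)c2ccc(cc2)[N+](=O)[O-])c2cc(OC)c(OC)c(OC)c2)c(OC)c1 | intermediate
18 | (1S,2R)-2-(4-allyl-2,6-dimethoxyphenoxy)-1-(3,4,5-trimethoxyphenyl)propan-1-ol | C=CCc1cc(OC)c(O[C@H](C)[C@@H](O)c2cc(OC)c(OC)c(OC)c2)c(OC)c1 | target

**Totals**
Total step count: 11. Longest linear sequence: 11 steps (1 → 18); 2, 5 and 8 are bought.

**Three steps most likely to fail**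

Step 4 (aldol). The 2,6-dimethoxyaryloxy group is bulky and can coordinate boron, and the aldehyde is electron-rich, so conversion or facial selectivity may suffer. The fallback sets out from acid 4. EDC·HCl/DMAP coupling with (S)-4-benzylthiazolidine-2-thione gives (S)-2-(4-allyl-2,6-dimethoxyphenoxy)-1-(4-benzyl-2-thioxothiazolidin-3-yl)ethan-1-one F1. Its chlorotitanium enolate (TiCl4, i-Pr2NEt, NMP, CH2Cl2, −78 → 0 °C, Evans-syn conditions) adds to aldehyde 8 to give the syn adduct (2S,3R)-2-(4-allyl-2,6-dimethoxyphenoxy)-1-[(S)-4-benzyl-2-thioxothiazolidin-3-yl]-3-hydroxy-3-(3,4,5-trimethoxyphenyl)propan-1-one F2. TBSOTf/2,6-lutidine gives its tert-butyldimethylsilyl ether F3, and NaBH4 in THF/EtOH reduces the labile thioimide directly to alcohol 13, where the route is rejoined.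

Step 6 (reductive auxiliary removal). On this hindered α-aryloxy-β-silyloxy imide, hydride may attack the ring carbonyl or the reaction may stall. The fallback sets out from the unprotected aldol 11. Me3Al/MeNH(OMe)·HCl (CH2Cl2, −20 → 0 °C), assisted by the free β-hydroxyl, gives (2S,3R)-2-(4-allyl-2,6-dimethoxyphenoxy)-3-hydroxy-N-methoxy-N-methyl-3-(3,4,5-trimethoxyphenyl)propanamide F4. TBSOTf/2,6-lutidine gives the silylated Weinreb amide F5, DIBAL-H (THF, −78 °C) gives (2S,3R)-2-(4-allyl-2,6-dimethoxyphenoxy)-3-[(tert-butyldimethylsilyl)oxy]-3-(3,4,5-trimethoxyphenyl)propanal F6, and immediate NaBH4 reduction (MeOH, 0 °C) returns to the route at 13.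

Step 10 (Mitsunobu inversion). The alcohol is hindered and benzylic on an electron-rich ring, so elimination or partial SN1 loss of stereochemical integrity at C7 is possible. The fallback sets out from 16. Dess–Martin periodinane (NaHCO3, CH2Cl2, 0 °C) gives (R)-2-(4-allyl-2,6-dimethoxyphenoxy)-1-(3,4,5-trimethoxyphenyl)propan-1-one F7. Chelation-controlled reduction with Zn(BH4)2 (Et2O, −20 °C) delivers hydride anti to the methyl group in the zinc chelate and gives the anti (7S,8R) alcohol, the target 18, directly; any residual 16 is removed by chromatography and recycled.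

**Further compounds**
F1 | step 4 | (S)-2-(4-allyl-2,6-dimethoxyphenoxy)-1-(4-benzyl-2-thioxothiazolidin-3-yl)ethan-1-one | C=CCc1cc(OC)c(OCC(=O)N2[C@@H](Cc3ccccc3)CSC2=S)c(OC)c1
F2 | step 4 | (2S,3R)-2-(4-allyl-2,6-dimethoxyphenoxy)-1-[(S)-4-benzyl-2-thioxothiazolidin-3-yl]-3-hydroxy-3-(3,4,5-trimethoxyphenyl)propan-1-one | C=CCc1cc(OC)c(O[C@@H]([C@H](O)c2cc(OC)c(OC)c(OC)c2)C(=O)N2[C@@H](Cc3ccccc3)CSC2=S)c(OC)c1
F3 | step 4 | (2S,3R)-2-(4-allyl-2,6-dimethoxyphenoxy)-1-[(S)-4-benzyl-2-thioxothiazolidin-3-yl]-3-[(tert-butyldimethylsilyl)oxy]-3-(3,4,5-trimethoxyphenyl)propan-1-one | C=CCc1cc(OC)c(O[C@@H]([C@H](O[Si](C)(C)C(C)(C)C)c2cc(OC)c(OC)c(OC)c2)C(=O)N2[C@@H](Cc3ccccc3)CSC2=S)c(OC)c1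
F4 | step 6 | (2S,3R)-2-(4-allyl-2,6-dimethoxyphenoxy)-3-hydroxy-N-methoxy-N-methyl-3-(3,4,5-trimethoxyphenyl)propanamide | C=CCc1cc(OC)c(O[C@@H]([C@H](O)c2cc(OC)c(OC)c(OC)c2)C(=O)N(C)OC)c(OC)c1
F5 | step 6 | (2S,3R)-2-(4-allyl-2,6-dimethoxyphenoxy)-3-[(tert-butyldimethylsilyl)oxy]-N-methoxy-N-methyl-3-(3,4,5-trimethoxyphenyl)propanamide | C=CCc1cc(OC)c(O[C@@H]([C@H](O[Si](C)(C)C(C)(C)C)c2cc(OC)c(OC)c(OC)c2)C(=O)N(C)OC)c(OC)c1
F6 | step 6 | (2S,3R)-2-(4-allyl-2,6-dimethoxyphenoxy)-3-[(tert-butyldimethylsilyl)oxy]-3-(3,4,5-trimethoxyphenyl)propanal | C=CCc1cc(OC)c(O[C@@H]([C@H](O[Si](C)(C)C(C)(C)C)c2cc(OC)c(OC)c(OC)c2)C=O)c(OC)c1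
F7 | step 10 | (R)-2-(4-allyl-2,6-dimethoxyphenoxy)-1-(3,4,5-trimethoxyphenyl)propan-1-one | C=CCc1cc(OC)c(O[C@H](C)C(=O)c2cc(OC)c(OC)c(OC)c2)c(OC)c1
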